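Per minute, E in both earlier runs gains little at first and then a nearly constant share of the charge, so the new flask is reckoned here by joining those two ends.

| flask | G | Z | remark | time |
|---|---|---|---|---|
| north-west | 22 mM | 0.80 equiv | run made earlier |  |
| south-east | 35 mM | 0.80 equiv | run made earlier |  |
| flask | 16 mM | 0.800 equiv |  | 30 min |

| run | time / min | E / % | G / % |
|---|---|---|---|
| north-west | 4.00 | 5.0 | 71.7 |
| north-west | 8.00 | 11.8 | 53.0 |
| north-west | 10.0 | 14.7 | 47.9 |
| north-west | 15.0 | 23.7 | 37.0 |
| north-west | 20.0 | 31.1 | 30.2 |
| south-east | 1.33 | 0.4 | 82.4 |
| south-east | 2.50 | 2.3 | 71.4 |
| south-east | 5.00 | 7.3 | 53.7 |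
| south-east | 10.0 | 17.4 | 35.1 |
| south-east | 20.0 | 34.0 | 19.8 |

(each reading ± 0.5 percentage points)

- amount of E in percent of the G charged, at 3.0 min, 10 min, 20 min and 30 min



How fast does E start? In the south-east run G falls to 82.4% by 1.33 min, which reads as a first-order constant of 0.146 /min. Z stands at the same equivalents in each flask, so this constant is scaled with the charge, and the new flask gets 0.0665 /min. Between 2.50 min and 5.00 min of that run, the gain of E, set against the material missing from G + E, reads as 0.0613 /min. The product of these two constants is the starting acceleration of E.

How fast does E climb? From 10.0 min to 20.0 min E gains 16 percentage points in the north-west run and 17 points in the south-east run, although the charges differ by a factor of 1.59. The new flask is therefore given the same climb, 0.0165 /min as a share of the charge.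

Where do the ends meet? The climb divided by the starting acceleration, 4.05 min, is the join time, the moment in this reckoning when the rising slope of E reaches the climb; with the climb and the second constant held the same, it scales as one over the charge. The asked time of 3.0 min lies before it, so the acceleration gives 1.83%. Later, E is reckoned on a straight line, the climb times the time less half the join time: 13.2%, 29.7% and 46.2%. The last figure lies past the last reading of the earlier runs and assumes that the climb lasts.

The forecast, noting that “The E curves start with a lag”, gives 2%, 13%, 29% and 43%, ending below this line.

The flask gives 1.94%, 12.7%, 27.7% and 38.0%.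

    G + L → X (k = 0.0350 /M/s)
    G + Z → L (k = 0.0940 /M/s)
    L → E (k = 0.00130 /s)
    G + E → D (k = 0.00840 /M/s)

At 30 min E in the flask stands below the line: L is then made, each step taken net, at about half the rate at which it is used up, and it has dropped from 20.4% at 15.0 min to 11.5%. At 10 min, past the join time of 4.05 min, the line's 13.2% stands beside the flask's 12.7%. Scaled to the north-west run, the join time becomes 2.94 min, which puts E at 4.17% at 4.00 min, where the reading is 5.0%.

The runs are simulated from invented constants, and the scatter is random.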